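I began with the easy step, the loss of starting material to side product, which needs no gas and runs with 0.041 /s. The capture of dissolved gas by starting material to give target runs with 9.0 /M/s and draws on the same starting material, so I divided one rate by the other. Starting material and time both cancelled, and the ratio was the dissolved gas over 4.56 mM, the even-split level, at which target and side product form equally fast.

starting material 0.20 M; gas phase 70 mM (held); time 25 s

- blue: doubling the saturation concentration of gas phase, all else as stated
- ochre: doubling the transfer coefficient of step 1, all else as stated

1. target at 25 s, in percent of the starting material charged
2. the change that raises the amount of target at 25 s, in percent of the starting material charged most ("none" if none brings more than 2 percentage points) (blue / ochre / none)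
3. amount of target at 25 s, in percent of the starting material charged, after ochre

- two of one species on the left: rate k times its square, two consumed each time
- at the start none of the gas is dissolved
- run time (flask): 25 s

In the first instants no gas was dissolved, so the starting material that reacted became side product. Gas entered at 9.10 mM/s. Starting material took it up at 1.80 /s, a pseudo-first-order capture, while falling transfer and decomposition together took 0.260 /s, a far slower pull. Within about 0.485 s I therefore put the gas at 4.42 mM, close to the even-split level, so about half of the starting material consumed became target. I dropped the homo dimer, because its pull of 0.00883 /s at that level was far weaker than 0.260 /s.

In the middle, starting material thinned, capture weakened and the gas level rose, so later portions favoured target. Decomposition kept its pull of 0.13 /s on the gas while capture's pull fell with the starting material, so I expected decomposition to take more of the gas than capture once starting material stood below 14.4 mM. Summing the ratio over the starting material spent, without any clock, I reckoned 65.1 % target from a fully spent charge, 78.3 % after blue and 76.3 % after ochre, so blue came out ahead.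

The forecast gave 61 %, and 74 % after ochre, and chose blue, holding that “raising the saturation level also keeps a larger driving force as dissolved gas builds up”. The flask gave 60.0 % at 25 s, 5.1 percentage points below my figure, with 2.6 % of the starting material left; ochre gave 73.3 %, and blue gained 15 points against 13 points for ochre.

    gas phase ⇌ dissolved gas, rate k1*(csat - [dissolved gas]) (k1 = 0.13 /s, csat = 70 mM)
    2 dissolved gas → homo dimer (k2 = 1.0 /M/s)
    dissolved gas → decomposed reagent (k3 = 0.13 /s)
    starting material → side product (k4 = 0.041 /s)
    starting material + dissolved gas → target (k5 = 9.0 /M/s)

In this flask the dissolved gas stood at 0.00494 M after 2.50 s, 1.08 times the even-split level, and at 0.0232 M after 25.0 s, 5.09 times it, when starting material was going to target 5.1 times as fast as to side product. In the neighbour flask with 0.50 M of starting material, the dissolved gas after 25.0 s stood at 0.00964 M, 2.11 times the even-split level, and side product at 49.5 % held more than target at 37.5 %.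

The numbers of this flask were chosen freely, and the outcome is calculated.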